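The readings were computed on assumed constants, and the scatter is random.

**Small charge.** A small charge of second catalyst, 0.10 mM in the blue run and 0.20 mM in the green, is what separates two runs. You want to know what it changes, and what that says about four ways of adding the same reagents.

| setting | blue | green | dusk | autumn | spring | dawn |
|---|---|---|---|---|---|---|
| substrate | 0.10 M | 0.10 M | 0.10 M (fed, over 15 min) | 0.10 M | 0.10 M | 0.10 M |
| partner | 0.15 M | 0.15 M | 0.150 M | 0.150 M (fed, over 15 min) | 0.150 M (in portions, 3, over 15 min) | 0.150 M |
| second catalyst | 0.10 mM | 0.20 mM | 0.10 mM | 0.10 mM | 0.10 mM | 0.10 mM |
| precatalyst | 2 mM | 2 mM | 2.0 mM | 2.0 mM | 2.0 mM | 2.0 mM |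
| remark | run made earlier | run made earlier | all else is in the flask from the start; the feed brings no volume worth counting | all else is in the flask from the start; the feed brings no volume worth counting | first portion at the start, last at 15 min | everything together at the start |
| time |  |  | 20 min | 20 min | 20 min | 20 min |

- blue (time / min: target / %, over-reaction product / %): 1.00: 35, 5; 2.00: 49, 12; 5.00: 50, 30; 12.0: 47, 45
- green (time / s: target / %, over-reaction product / %): 30.0: 33, 4; 60.0: 51, 5; 90.0: 63, 9; 120: 62, 14

(each reading ± 1.5 percentage points)

1. the flask with the highest share of target in target plus over-reaction product ("all alike" if they lie within 1.5 percentage points) (dusk / autumn / spring / dawn / all alike)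
2. share of target in target plus over-reaction product at the end, dusk
3. share of target in target plus over-reaction product at the end, autumn
4. share of target in target plus over-reaction product at the end, spring
5. share of target in target plus over-reaction product at the end, dawn

**Two runs.** At 2 min the green run holds target 62%, more than the blue run's 49% at the same clock time. Yet over-reaction product differs by 2 percentage points, against a scatter of 1.5 points.

**Wear rate.** Count each target as one partner used and each over-reaction product as two. Between 2.00 min and 5.00 min the blue run gains over-reaction product at 0.0600 min⁻¹ of the substrate charge. Target averages 49.5% there, and the fraction of partner left averages 39.0%. Dividing gives 0.311 min⁻¹. This is the wear rate: the fraction of standing target lost per minute, per whole partner charge left. Multiplied by the partner fraction, it is a pseudo-first-order constant.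

Around 1.5 min the green run gives 0.311 min⁻¹, the same reading. So the two runs match in over-reaction product because green's extra target meets less partner: 40.0% left against blue's 51.3%.

**My reckoning.** Dawn is the blue recipe. Blue's last reading has a share of 51.1% at 12.0 min, and wear there still runs at 0.0127 min⁻¹ of the charge. So I put dawn below that share at 20 min. Feeding partner keeps its fraction low while target builds, so I expect autumn and spring above dawn. Feeding substrate leaves partner high against little target, so I expect dusk below dawn.

**The forecast.** It names spring, with dusk 43%, autumn 54%, spring 57% and dawn 46%. Of dosing partner it says: “dosing it doesn't change selectivity at a given conversion”. My reckoning puts autumn and spring above dawn and dusk below it. It does not rank spring against autumn, and it gives none of these numbers.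

    substrate + free catalyst → free catalyst + intermediate (k = 163 L mol⁻¹ s⁻¹)
    partner + second catalyst + intermediate → second catalyst + target (k = 801 L² mol⁻² s⁻¹)
    partner + target → over-reaction product (k = 0.0342 L mol⁻¹ s⁻¹)
    precatalyst → free catalyst (k = 0.0753 s⁻¹)

**The flasks.** spring leads, with spring 55.6%, autumn 52.7%, dawn 45.2% and dusk 41.5%. At 20.0 min the wear rate gives spring a loss of 0.0227 min⁻¹ of the charge, and target is made at 0.548 of the rate at which it is used up. With dawn's partner 3.15% and target 42.4%, the same rate gives 0.00415 min⁻¹, so spring is wearing faster than dawn. Read at 200 min, spring holds target 39.9% and dawn 39.9%.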